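The ring is numbered as a cembrane. C1 carries the isopropenyl group, C2 the secondary acetate, C7 the free hydroxyl and C8 the exocyclic methylene of the 14-membered ring. Everything rests on cutting C9–C10, the central σ-bond of the 1,5-diene CH2=C8–C9–C10–C11=C12. One palladium-catalysed intramolecular allyl–allyl cross-coupling closes the carbocycle there and leaves no activating group behind. It exploits that C8 bears two CH2 groups, which become equivalent termini of one η3-allyl unit, so regiocontrol is needed only at the geranyl-type end. The precursor is an open C20 chain ending in a 2-substituted allyl bromide and an (E)-allyl pinacolboronate, stitched together by a geraniol-derived bis(boronate).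

Key step: step 13

Remark on numbering: C18 is the CH2O carbon on C4 and C19 is the exocyclic methylene carbon on C8. TBS = tert-butyldimethylsilyl, pin = pinacolato.
Assumption: (R)-TRIP is taken to expose the Re face of enal 13, the sense it shows with other aldehydes. Its antipode would be used otherwise.

Step 1
Reactants: 1 (R)-α-hydroxy-γ-butyrolactone
Product: 2 (3R)-3-(tert-butyldimethylsilyloxy)oxolan-2-one
Conditions: TBSCl, imidazole, DMF, rt
Reagents that add atoms: tert-butyldimethylsilyl chloride, CC(C)(C)[Si](C)(C)Cl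
Why: Routine silylation of a secondary alcohol that leaves the lactone and the chiral-pool stereocentre (future C7) untouched.

Step 2
Reactants: 2 (3R)-3-(tert-butyldimethylsilyloxy)oxolan-2-one
Product: 4 (3R)-3-(TBS-oxy)-4-[(trimethylsilyl)methyl]pent-4-en-1-ol, via bis(silylmethyl)carbinol 3 (not isolated)
Conditions: CeCl3 (5 equiv), Me3SiCH2MgCl (5 equiv), THF, −78 °C to rt; aq NH4Cl; then SiO2, CH2Cl2, rt
Reagents that add atoms: (trimethylsilyl)methylmagnesium chloride, C[Si](C)(C)C[Mg]Cl
Why: The weakly basic organocerium reagent should add twice to the lactone carbonyl without enolising the α-stereocentre, and β-hydroxysilane 3 then undergoes acid-induced Peterson elimination to the 2-substituted allylsilane while the ring oxygen is released as the primary alcohol.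

Step 3
Reactants: 4 (3R)-3-(TBS-oxy)-4-[(trimethylsilyl)methyl]pent-4-en-1-ol
Product: 5 (3R)-3-(TBS-oxy)-5-iodo-2-[(trimethylsilyl)methyl]pent-1-ene
Conditions: PPh3, I2, imidazole (premixed), CH2Cl2, 0 °C
Reagents that add atoms: iodine, [I][I]
Why: Appel iodination with the preformed phosphonium iodide displaces only the activated primary hydroxyl by SN2, so no free iodine meets the allylsilane.

Step 4
Reactants: 6 but-2-yne-1,4-diol
Product: 7 4-(TBS-oxy)but-2-yn-1-ol
Conditions: 6 (3 equiv), TBSCl (1 equiv), imidazole, THF/DMF, 0 °C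
Reagents that add atoms: tert-butyldimethylsilyl chloride, CC(C)(C)[Si](C)(C)Cl
Why: Statistical monosilylation of a symmetrical diol used in excess.

Step 5
Reactants: 7 4-(TBS-oxy)but-2-yn-1-ol
Product: 9 (Z)-4-(TBS-oxy)-3-iodobut-2-en-1-ol, via cyclic alkenylalanate 8 (not isolated)
Conditions: NaAlH2(OCH2CH2OMe)2, THF, 0 °C to rt; then I2, −78 to 0 °C
Reagents that add atoms: iodine, [I][I]
Why: Hydroxyl-directed trans-hydroalumination places aluminium on the distal alkyne carbon inside five-membered alanate 8, and iodinolysis with retention gives the vinyl iodide with iodine cis to CH2OH, which fixes the later C3=C4 geometry.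

Step 6
Reactants: 9 (Z)-4-(TBS-oxy)-3-iodobut-2-en-1-ol
Product: 10 (Z)-4-(TBS-oxy)-3-iodobut-2-enal
Conditions: MnO2 (excess), CH2Cl2, rt
Reagents that add atoms: none
Why: Chemoselective MnO2 oxidation of a primary allylic alcohol to the enal that spares the vinyl iodide and the silyl ether.

Step 7
Reactants: 5 (3R)-3-(TBS-oxy)-5-iodo-2-[(trimethylsilyl)methyl]pent-1-ene; 10 (Z)-4-(TBS-oxy)-3-iodobut-2-enal
Product: 12 (2E,6R)-6-(TBS-oxy)-3-[(TBS-oxy)methyl]-7-[(trimethylsilyl)methyl]octa-2,7-dienal, via alkylzinc iodide 11 (not isolated)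
Conditions: 5, Zn dust, LiCl, THF, 40 °C; then 10, PdCl2(dppf) (3 mol%), THF, rt
Reagents that add atoms: none
Why: Negishi sp3–sp2 coupling, in which alkylzinc 11 tolerates aldehyde, silyl ethers and allylsilane, the bidentate ligand holds back β-hydride elimination, and the alkyl group replaces iodine with retention so that the chain (C5) ends cis to the formyl group (C2).

Step 8
Reactants: 12 (2E,6R)-6-(TBS-oxy)-3-[(TBS-oxy)methyl]-7-[(trimethylsilyl)methyl]octa-2,7-dienal
Product: 13 (2E,6R)-7-(bromomethyl)-6-(TBS-oxy)-3-[(TBS-oxy)methyl]octa-2,7-dienal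
Conditions: N-bromosuccinimide (1.0 equiv), propylene oxide, THF, −78 to −20 °C
Reagents that add atoms: N-bromosuccinimide, O=C1CCC(=O)N1Br
Why: Electrophilic bromodesilylation (SE2′) strikes the allylsilane, by far the most nucleophilic alkene because the only other one is the electron-poor enal, and the allylic transposition is degenerate since both allyl termini are CH2.

Step 9
Reactants: 14 geranyl acetate
Product: 15 (2E,6E)-8-hydroxy-3,7-dimethylocta-2,6-dien-1-yl acetate
Conditions: SeO2 (10 mol%), salicylic acid (10 mol%), tBuOOH, CH2Cl2, rt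
Reagents that add atoms: tert-butyl hydroperoxide, CC(C)(C)OO
Why: Catalytic SeO2 allylic oxidation (ene reaction followed by a [2,3]-sigmatropic shift) attacks the more electron-rich terminal trisubstituted alkene and selects its (E)-methyl group.

Step 10
Reactants: 15 (2E,6E)-8-hydroxy-3,7-dimethylocta-2,6-dien-1-yl acetate
Product: 16 (2E,6E)-2,6-dimethylocta-2,6-diene-1,8-diyl diacetate
Conditions: Ac2O, pyridine, rt
Reagents that add atoms: acetic anhydride, CC(=O)OC(C)=O
Why: Plain acetylation turns the second allylic oxygen into the same leaving group as the first.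

Step 11
Reactants: 16 (2E,6E)-2,6-dimethylocta-2,6-diene-1,8-diyl diacetate
Product: 17 (2E,6E)-2,6-dimethyl-1,8-bis(pinacolatoboryl)octa-2,6-diene
Conditions: B2pin2 (2.2 equiv), Pd2(dba)3 (3 mol%), DMSO, 50 °C
Reagents that add atoms: bis(pinacolato)diboron, CC1(C)OB(B2OC(C)(C)C(C)(C)O2)OC1(C)C
Why: Miyaura-type borylation of allylic acetates through η3-allylpalladium intermediates should put boron on the primary terminus of each allyl unit and keep both (E)-alkenes, while the absence of phosphine and base holds back allyl–allyl coupling.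

Step 12
Reactants: 13 (2E,6R)-7-(bromomethyl)-6-(TBS-oxy)-3-[(TBS-oxy)methyl]octa-2,7-dienal; 17 (2E,6E)-2,6-dimethyl-1,8-bis(pinacolatoboryl)octa-2,6-diene
Product: 19 open-chain (1R,2S,7R,3E,11E) bromo boronate with C2-OH, C7-OTBS, C18-OTBS, CH2Br (C9) on C8(=CH2), CH2B(pin) as C10 and isopropenyl on C1, via borate ester 18 (not isolated)
Conditions: 17 (1.3 equiv), (R)-3,3′-bis(2,4,6-triisopropylphenyl)-1,1′-binaphthyl-2,2′-diyl hydrogen phosphate ((R)-TRIP, 10 mol%), 4 Å MS, toluene, −30 °C; aq NaHCO3
Reagents that add atoms: none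
Why: Chiral-phosphoric-acid-catalysed allylboration through a closed Zimmerman–Traxler chair, in which the (E)-γ-monosubstituted boronate terminus gives the anti C1/C2 relationship and creates the isopropenyl group, the catalyst selects the Re face of the enal to set (1R,2S) independently of remote C7, and the γ,γ-disubstituted terminus, which would have to build a quaternary carbon, should react far more slowly and survive.

Step 13
Reactants: 19 open-chain (1R,2S,7R,3E,11E) bromo boronate
Product: 20 (1R,2S,3E,7R,11E)-7-(TBS-oxy)-4-[(TBS-oxy)methyl]-12-methyl-8-methylidene-1-(prop-1-en-2-yl)cyclotetradeca-3,11-dien-2-ol (cembrane numbering)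
Conditions: Pd2(dba)3 (5 mol%), PPh3 (20 mol%), CsF (5 equiv), THF, 50 °C, syringe-pump addition to about 1 mM
Reagents that add atoms: none
Why: Zerovalent palladium adds oxidatively to the C–Br bond to give an η3-allyl complex spanning C19–C8–C9, fluoride activates the C10 pinacolboronate for transmetalation, and the tethered bis(allyl)palladium eliminates reductively with formation of C9–C10. The closest known reaction type is the palladium-catalysed allyl–allyl cross-coupling of allylboronates with allyl halides, whose intramolecular counterpart is established for allylstannane/allyl ester pairs in small rings. The 14-membered carbocycle closes head-to-head (1,1′ reductive elimination), whereas the alternative 3,3′ mode would close a 12-membered ring at tertiary C12 with a quaternary carbon. No stereocentre is formed, C1, C2 and C7 are spectators, and the (E)-C11=C12 geometry should persist because syn/anti exchange would require palladium on the tertiary carbon. Regiocontrol is needed only at the geranyl-type allyl, where the primary C10 terminus, the monodentate phosphine and ring strain all favour the linear mode, since the two CH2 termini on C8 are constitutionally equivalent and either one gives the same exocyclic methylene. Chemoselectivity rests on 19 holding a single C–Br bond and no allylic ester (C2-OH free, C7 and C18 as silyl ethers), and oligomerisation is held back by slow addition at high dilution.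

Step 14
Reactants: 20 macrocyclic C2 alcohol
Product: 21 (1R,2S,3E,7R,11E) C2 acetate of 20 (C7-OTBS and C18-OTBS retained)
Conditions: Ac2O, pyridine, 4-dimethylaminopyridine (10 mol%), CH2Cl2, 0 °C to rt
Reagents that add atoms: acetic anhydride, CC(=O)OC(C)=O
Why: Nucleophile-catalysed acetylation of the only free hydroxyl (C2) with retention of configuration, the other two oxygens being masked as silyl ethers.

Step 15
Reactants: 21 C2 acetate bis(silyl ether)
Product: 22 (1R,2S,3E,7R,11E)-7-hydroxy-4-(hydroxymethyl)-12-methyl-8-methylidene-1-(prop-1-en-2-yl)cyclotetradeca-3,11-dien-2-yl acetate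
Conditions: HF·pyridine, pyridine, THF, 0 °C to rt
Reagents that add atoms: none
Why: Fluoride-driven cleavage of both silyl ethers under buffered conditions that should neither hydrolyse nor shift the C2 acetate, which lies trans across C3=C4 from the C18 oxygen and far from C7.

Step 16
Reactants: 22 C7,C18-diol C2-acetate
Product: 23 target, (1R,2S,3E,7R,11E)-2-acetoxy-4-(acetoxymethyl)-12-methyl-8-methylidene-1-(prop-1-en-2-yl)cyclotetradeca-3,11-dien-7-ol
Conditions: AcCl (1.05 equiv), 2,4,6-collidine, CH2Cl2, −78 °C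
Reagents that add atoms: acetyl chloride, CC(=O)Cl
Why: Kinetically selective acylation of the unhindered primary allylic C18 hydroxyl over the secondary C7 hydroxyl with one equivalent of acyl chloride and a hindered pyridine base at low temperature.

Compound list
1 | (R)-α-hydroxy-γ-butyrolactone | O=C1OCC[C@H]1O | starting material
2 | (3R)-3-(TBS-oxy)oxolan-2-one | O=C1OCC[C@H]1O[Si](C)(C)C(C)(C)C | intermediate
3 | (3R)-3-(TBS-oxy)-5-(trimethylsilyl)-4-[(trimethylsilyl)methyl]pentane-1,4-diol | OCC[C@@H](O[Si](C)(C)C(C)(C)C)C(O)(C[Si](C)(C)C)C[Si](C)(C)C | intermediate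
4 | (3R)-3-(TBS-oxy)-4-[(trimethylsilyl)methyl]pent-4-en-1-ol | OCC[C@@H](O[Si](C)(C)C(C)(C)C)C(=C)C[Si](C)(C)C | intermediate
5 | (3R)-3-(TBS-oxy)-5-iodo-2-[(trimethylsilyl)methyl]pent-1-ene | ICC[C@@H](O[Si](C)(C)C(C)(C)C)C(=C)C[Si](C)(C)C | intermediate
6 | but-2-yne-1,4-diol | OCC#CCO | starting material
7 | 4-(TBS-oxy)but-2-yn-1-ol | OCC#CCO[Si](C)(C)C(C)(C)C | intermediate
8 | sodium cyclic alkenylalanate (five-membered Al–O–CH2–CH=C ring, two 2-methoxyethoxy ligands) | [Na+].COCCO[Al-]1(OCCOC)OCC=C1CO[Si](C)(C)C(C)(C)C | intermediate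
9 | (Z)-4-(TBS-oxy)-3-iodobut-2-en-1-ol | OC/C=C(I)/CO[Si](C)(C)C(C)(C)C | intermediate
10 | (Z)-4-(TBS-oxy)-3-iodobut-2-enal | O=C/C=C(I)/CO[Si](C)(C)C(C)(C)C | intermediate
11 | alkylzinc iodide from 5 | I[Zn]CC[C@@H](O[Si](C)(C)C(C)(C)C)C(=C)C[Si](C)(C)C | intermediate
12 | (2E,6R)-6-(TBS-oxy)-3-[(TBS-oxy)methyl]-7-[(trimethylsilyl)methyl]octa-2,7-dienal | O=C/C=C(/CO[Si](C)(C)C(C)(C)C)CC[C@@H](O[Si](C)(C)C(C)(C)C)C(=C)C[Si](C)(C)C | intermediate
13 | (2E,6R)-7-(bromomethyl)-6-(TBS-oxy)-3-[(TBS-oxy)methyl]octa-2,7-dienal | O=C/C=C(/CO[Si](C)(C)C(C)(C)C)CC[C@@H](O[Si](C)(C)C(C)(C)C)C(=C)CBr | intermediate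
14 | geranyl acetate | CC(C)=CCC/C(C)=C/COC(C)=O | starting material
15 | (2E,6E)-8-hydroxy-3,7-dimethylocta-2,6-dien-1-yl acetate | OC/C(C)=C/CC/C(C)=C/COC(C)=O | intermediate
16 | (2E,6E)-2,6-dimethylocta-2,6-diene-1,8-diyl diacetate | CC(=O)OC/C(C)=C/CC/C(C)=C/COC(C)=O | intermediate
17 | (2E,6E)-2,6-dimethyl-1,8-bis(pinacolatoboryl)octa-2,6-diene | CC1(C)OB(C/C(C)=C/CC/C(C)=C/CB2OC(C)(C)C(C)(C)O2)OC1(C)C | intermediate
18 | C2 O-B(pin) borate ester of 19 | CC1(C)OB(C/C=C(\C)CC[C@H](C(=C)C)[C@@H](OB2OC(C)(C)C(C)(C)O2)/C=C(/CO[Si](C)(C)C(C)(C)C)CC[C@@H](O[Si](C)(C)C(C)(C)C)C(=C)CBr)OC1(C)C | intermediate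
19 | open-chain (1R,2S,7R,3E,11E) bromo boronate | CC1(C)OB(C/C=C(\C)CC[C@H](C(=C)C)[C@@H](O)/C=C(/CO[Si](C)(C)C(C)(C)C)CC[C@@H](O[Si](C)(C)C(C)(C)C)C(=C)CBr)OC1(C)C | intermediate
20 | macrocyclic C2 alcohol, C7-OTBS, C18-OTBS | C=C1CC/C=C(\C)CC[C@H](C(=C)C)[C@@H](O)/C=C(/CO[Si](C)(C)C(C)(C)C)CC[C@H]1O[Si](C)(C)C(C)(C)C | intermediate
21 | macrocyclic C2 acetate, C7-OTBS, C18-OTBS | C=C1CC/C=C(\C)CC[C@H](C(=C)C)[C@@H](OC(C)=O)/C=C(/CO[Si](C)(C)C(C)(C)C)CC[C@H]1O[Si](C)(C)C(C)(C)C | intermediate
22 | macrocyclic C2 acetate, C7,C18-diol | C=C1CC/C=C(\C)CC[C@H](C(=C)C)[C@@H](OC(C)=O)/C=C(/CO)CC[C@H]1O | intermediate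
23 | target CNP0077636.1 | C=C1CC/C=C(\C)CC[C@H](C(=C)C)[C@@H](OC(C)=O)/C=C(/COC(C)=O)CC[C@H]1O | target

Total step count: 16. Longest linear sequence: 10 steps (1, 2, 3, 7, 8, 12, 13, 14, 15, 16). The branch 4, 5, 6, 7, … is equally long.

Steps most likely to fail

Step 13. The slow ring closure may lose out to intermolecular coupling, to bond formation at the tertiary allyl terminus, or to protodeboronation. The fallback sets out from 19 and returns at 20. It replaces cross-coupling by a reductive coupling of two allyl bromides on zerovalent nickel, a closure established for 14-membered 1,5-diene rings.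
- The C–B bond of 19 would be oxidised (H2O2, pH 7 buffer, THF, 0 °C) to the bromo diol F1.
- The primary allylic hydroxyl of F1 would be brominated selectively (CBr4, PPh3, CH2Cl2, −20 °C) to the bis(allyl bromide) F2.
- F2 would be added slowly to Ni(cod)2 in DMF at 50 °C to give 20.

Step 12. The prenyl-type boronate terminus may transfer competitively, and facial selectivity on a β,β-disubstituted enal may be poor. The fallback sets out from 15 and 12 and returns at 19. It uses an allylchromium nucleophile, so only one boronate is ever present.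
- Selective borylation of the acetate terminus of 15 (B2pin2, Pd2(dba)3, DMSO) would give the hydroxy boronate F3.
- Appel bromination of F3 would give the bromo boronate F4.
- An anti-selective Nozaki–Hiyama–Kishi-type allylation of silane-bearing enal 12 (CrCl2, chiral oxazoline–sulfonamide ligand, Et3N, THF) would give the allylsilane alcohol F5.
- Bromodesilylation of F5 with N-bromosuccinimide at −78 °C leads to 19.

Step 7. The β-iodoenal may lose its alkene geometry, suffer 1,2-addition, or the alkylpalladium may undergo β-hydride elimination. The fallback sets out from 5 and 9 and returns at 12. It couples at the alcohol oxidation level with boron instead of zinc.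
- Iodide 5 would be lithiated (tBuLi, Et2O, −78 °C) to the alkyllithium F6.
- F6 would be trapped with 9-methoxy-9-borabicyclo[3.3.1]nonane as the borate F7.
- F7 would be joined to vinyl iodide 9 by B-alkyl Suzuki–Miyaura coupling (PdCl2(dppf), K3PO4, DMF, rt) to give the dienol F8.
- MnO2 oxidation of F8 gives 12.

Further compounds
F1 | step 13 | open-chain bromo diol (C10-OH, C2-OH, C9-Br) | OC/C=C(\C)CC[C@H](C(=C)C)[C@@H](O)/C=C(/CO[Si](C)(C)C(C)(C)C)CC[C@@H](O[Si](C)(C)C(C)(C)C)C(=C)CBr
F2 | step 13 | open-chain bis(allyl bromide) (C9-Br, C10-Br, C2-OH) | BrC/C=C(\C)CC[C@H](C(=C)C)[C@@H](O)/C=C(/CO[Si](C)(C)C(C)(C)C)CC[C@@H](O[Si](C)(C)C(C)(C)C)C(=C)CBr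
F3 | step 12 | (2E,6E)-2,6-dimethyl-8-(pinacolatoboryl)octa-2,6-dien-1-ol | OC/C(C)=C/CC/C(C)=C/CB1OC(C)(C)C(C)(C)O1
F4 | step 12 | (2E,6E)-8-bromo-3,7-dimethylocta-2,6-dien-1-yl pinacolboronate | BrC/C(C)=C/CC/C(C)=C/CB1OC(C)(C)C(C)(C)O1
F5 | step 12 | open-chain (1R,2S,7R,3E,11E) allylsilane boronate alcohol | CC1(C)OB(C/C=C(\C)CC[C@H](C(=C)C)[C@@H](O)/C=C(/CO[Si](C)(C)C(C)(C)C)CC[C@@H](O[Si](C)(C)C(C)(C)C)C(=C)C[Si](C)(C)C)OC1(C)C
F6 | step 7 | alkyllithium from 5 | [Li]CC[C@@H](O[Si](C)(C)C(C)(C)C)C(=C)C[Si](C)(C)C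
F7 | step 7 | lithium B-alkyl-B-methoxy-9-borabicyclo[3.3.1]nonane borate | [Li+].CO[B-]1(CC[C@@H](O[Si](C)(C)C(C)(C)C)C(=C)C[Si](C)(C)C)C2CCCC1CCC2
F8 | step 7 | (2E,6R)-6-(TBS-oxy)-3-[(TBS-oxy)methyl]-7-[(trimethylsilyl)methyl]octa-2,7-dien-1-ol | OC/C=C(/CO[Si](C)(C)C(C)(C)C)CC[C@@H](O[Si](C)(C)C(C)(C)C)C(=C)C[Si](C)(C)C
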